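The eleven-membered carbocycle is opened between the carbinol carbon C1 and the quaternary CMe2 carbon C11 (farnesane locants), which unravels the ring to (2E,6R,7R)-6,7-epoxyfarnesal. Its isopropylidene terminus C10=C11 is a latent tertiary nucleophile: cobalt-hydride hydrogen-atom transfer to C10 gives the C11 radical, chromium captures it, and the tertiary alkylchromium adds to the enal carbonyl. One reductive operation thus closes the cycloundecene, creates the quaternary carbon next to the new carbinol, installs the C10 methylene and leaves the C2=C3 alkene and the oxirane untouched. The feature exploited is that ring atoms C10–C11 with the two methyl groups are a hydrometalated prenyl group. The epoxide stereocentres come from Sharpless epoxidation of geraniol.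

Key step: step 8

Remark: chain locants are used throughout (C1 carbinol carbon, C2=C3 alkene, C6/C7 oxirane carbons, C11 CMe2 carbon). In these locants the target is 1S,2E,6R,7R.

Step 1
Reactants: 1 geraniol
Product: 2 (2R,3R)-2,3-epoxygeraniol, [(2R,3R)-3-methyl-3-(4-methylpent-3-en-1-yl)oxiran-2-yl]methanol
Conditions: Ti(OiPr)4 (5 mol%), D-(−)-diisopropyl tartrate (6 mol%), t-BuOOH, 4 Å MS, CH2Cl2, −20 °C
Reagents that add atoms: tert-butyl hydroperoxide, CC(C)(C)OO
Why: Katsuki–Sharpless asymmetric epoxidation, in which the allylic hydroxyl binds the titanium tartrate so that only the C2=C3 alkene is oxidised and D-(−)-tartrate delivers oxygen to the face that gives the 2R,3R oxirane (C6 and C7 of the target), the remote trisubstituted alkene staying untouched.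

Step 2
Reactants: 2 (2R,3R)-2,3-epoxygeraniol
Product: 3 (2S,3R)-2-(iodomethyl)-3-methyl-3-(4-methylpent-3-en-1-yl)oxirane
Conditions: PPh3, I2, imidazole, CH2Cl2, 0 °C
Reagents that add atoms: iodine, II
Why: Appel-type iodination, in which iodide displaces the alkoxyphosphonium group at the primary carbon by SN2, so neither oxirane carbon is touched (the descriptor change from 2R to 2S is a CIP effect only).

Step 3
Reactants: 3 (2S,3R)-2-(iodomethyl)-3-methyl-3-(4-methylpent-3-en-1-yl)oxirane; 4 methyl acetoacetate
Product: 6 methyl 5-[(2R,3R)-3-methyl-3-(4-methylpent-3-en-1-yl)oxiran-2-yl]-3-oxopentanoate, via methyl acetoacetate dianion 5 (not isolated)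
Conditions: 4 (1.5 equiv), NaH, THF, 0 °C; n-BuLi, 0 °C; then 3, −78 → −10 °C; aq. NH4Cl
Reagents that add atoms: none
Why: γ-alkylation of the acetoacetate dianion, whose terminal non-stabilised carbanion should displace the primary iodide by SN2 much faster than it opens the trisubstituted oxirane, which forms the C4–C5 bond and leaves a β-keto ester for stereodefined alkene construction.

Step 4
Reactants: 6 methyl 5-[(2R,3R)-3-methyl-3-(4-methylpent-3-en-1-yl)oxiran-2-yl]-3-oxopentanoate
Product: 8 methyl (2Z)-3-[(diethoxyphosphoryl)oxy]-5-[(2R,3R)-3-methyl-3-(4-methylpent-3-en-1-yl)oxiran-2-yl]pent-2-enoate, via sodium Z-enolate 7 (not isolated)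
Conditions: NaH, Et2O, 0 °C; ClP(O)(OEt)2, 0 °C
Reagents that add atoms: diethyl chlorophosphate, CCOP(Cl)(=O)OCC
Why: O-phosphorylation of the chelated sodium enolate in ether should give the Z enol phosphate (phosphate cis to the ester), which is the geometric template for the trisubstituted alkene.

Step 5
Reactants: 8 methyl (2Z)-3-[(diethoxyphosphoryl)oxy]-5-[(2R,3R)-3-methyl-3-(4-methylpent-3-en-1-yl)oxiran-2-yl]pent-2-enoate
Product: 9 methyl (2E,6R,7R)-6,7-epoxyfarnesoate, methyl (2E)-3-methyl-5-[(2R,3R)-3-methyl-3-(4-methylpent-3-en-1-yl)oxiran-2-yl]pent-2-enoate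
Conditions: Me2CuLi (from MeLi and CuI), Et2O, −78 → −45 °C
Reagents that add atoms: lithium dimethylcuprate, C[Cu-]C.[Li+] (made in the flask from methyllithium, [Li]C)
Why: enol phosphate–cuprate coupling, a conjugate addition–elimination that replaces the phosphate with retention, so the methyl group ends up cis to the ester and the C2=C3 alkene is E, while the trisubstituted oxirane should be inert to the Gilman reagent at this temperature.

Step 6
Reactants: 9 methyl (2E,6R,7R)-6,7-epoxyfarnesoate
Product: 10 (2E,6R,7R)-6,7-epoxyfarnesol, (2E)-3-methyl-5-[(2R,3R)-3-methyl-3-(4-methylpent-3-en-1-yl)oxiran-2-yl]pent-2-en-1-ol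
Conditions: DIBAL-H (2.5 equiv), CH2Cl2, −78 °C; Rochelle salt work-up
Reagents that add atoms: none
Why: DIBAL-H reduction of the α,β-unsaturated ester by 1,2-hydride delivery should give the allylic alcohol at −78 °C, where the trisubstituted oxirane and both alkenes survive.

Step 7
Reactants: 10 (2E,6R,7R)-6,7-epoxyfarnesol
Product: 11 (2E,6R,7R)-6,7-epoxyfarnesal, (2E)-3-methyl-5-[(2R,3R)-3-methyl-3-(4-methylpent-3-en-1-yl)oxiran-2-yl]pent-2-enal
Conditions: activated MnO2, CH2Cl2, rt
Reagents that add atoms: none
Why: MnO2 oxidation is selective for allylic alcohols, stops at the aldehyde and should neither isomerise the E alkene nor touch the oxirane.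

Step 8
Reactants: 11 (2E,6R,7R)-6,7-epoxyfarnesal
Product: 13 (1S,2E,6R,7R)-6,7-epoxy-3,7,11,11-tetramethylcycloundec-2-en-1-ol [(1R,4E,6S,11R)-4,7,7,11-tetramethyl-12-oxabicyclo[9.1.0]dodec-4-en-6-ol], via tertiary alkylchromium(III) species 12 (not isolated)
Conditions: Co(Sal-tBu,tBu)Cl (10 mol%), CrCl3·3THF (1.0 equiv), indane-bis(oxazoline) ligand (1.1 equiv, antipode giving 1S), PhSiH3 (1.5 equiv), THF, 2 mM (slow addition of 11), 23 °C; aq. NaHCO3
Reagents that add atoms: none
Why: Proposed new method: Co(III)–H, formed from the salen complex and PhSiH3, should transfer a hydrogen atom to C10 of the only electron-rich alkene, the tertiary C11 radical is trapped by Cr(II) (kept available by Co(II)/Cr(III) electron exchange), and the tertiary alkylchromium(III) 12 adds 1,2 to the enal, so the net event is a Markovnikov hydrometalation followed by carbonyl addition. The closest known reaction type is the intermolecular Co(salen)/Cr-catalysed branch-selective coupling of unactivated alkenes with aldehydes (MHAT combined with a Nozaki–Hiyama–Kishi-type addition), which has not been used to close a ring. The 11-membered carbocycle closes in an 11-exo-trig mode onto C1=O under high dilution, and the attacking carbon becomes the quaternary C11. C1 is the only new stereocentre: the s-trans enal offers two faces to a tether that must loop over one of them, and the chiral bis(oxazoline) ligand on chromium (reagent control) is meant to direct C11 to the Re face, which gives 1S. The step needs HAT at C10=C11 and not at C2=C3, 1,2- and not 1,4-addition, and an intact oxirane; the first is secured because C6=C7 is already masked as the epoxide and the enal alkene is electron-poor, the second is intrinsic to organochromium reagents, and the third by the neutral, weakly Lewis-acidic Cr(III)/silane medium.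

Step 9
Reactants: 13 (1S,2E,6R,7R)-6,7-epoxy-3,7,11,11-tetramethylcycloundec-2-en-1-ol; 14 4-methoxybenzoyl chloride
Product: 15 (1S,2E,6R,7R)-6,7-epoxy-3,7,11,11-tetramethylcycloundec-2-en-1-yl 4-methoxybenzoate [(1R,4E,6S,11R)-4,7,7,11-tetramethyl-12-oxabicyclo[9.1.0]dodec-4-en-6-yl 4-methoxybenzoate]
Conditions: 14, DMAP, Et3N, CH2Cl2, 0 → 40 °C
Reagents that add atoms: none
Why: DMAP-catalysed acylation through the N-acylpyridinium ion should esterify the hindered allylic alcohol on oxygen without breaking a bond to C1, so 1S is retained, and the base-buffered medium spares the oxirane.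

Compound list
1 | geraniol, (2E)-3,7-dimethylocta-2,6-dien-1-ol | OC/C=C(\C)CCC=C(C)C | starting material
2 | (2R,3R)-2,3-epoxygeraniol, [(2R,3R)-3-methyl-3-(4-methylpent-3-en-1-yl)oxiran-2-yl]methanol | OC[C@H]1O[C@]1(C)CCC=C(C)C | intermediate
3 | (2S,3R)-2-(iodomethyl)-3-methyl-3-(4-methylpent-3-en-1-yl)oxirane | IC[C@H]1O[C@]1(C)CCC=C(C)C | intermediate
4 | methyl acetoacetate | COC(=O)CC(C)=O | starting material
5 | methyl acetoacetate dianion (sodium lithium salt, formed in the flask) | [Li+].[Na+].[CH2-]C(=O)[CH-]C(=O)OC | intermediate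
6 | methyl 5-[(2R,3R)-3-methyl-3-(4-methylpent-3-en-1-yl)oxiran-2-yl]-3-oxopentanoate | COC(=O)CC(=O)CC[C@H]1O[C@]1(C)CCC=C(C)C | intermediate
7 | sodium (Z)-enolate of 6 (formed in the flask) | [Na+].COC(=O)/C=C(\[O-])CC[C@H]1O[C@]1(C)CCC=C(C)C | intermediate
8 | methyl (2Z)-3-[(diethoxyphosphoryl)oxy]-5-[(2R,3R)-3-methyl-3-(4-methylpent-3-en-1-yl)oxiran-2-yl]pent-2-enoate | COC(=O)/C=C(\OP(=O)(OCC)OCC)CC[C@H]1O[C@]1(C)CCC=C(C)C | intermediate
9 | methyl (2E,6R,7R)-6,7-epoxyfarnesoate | COC(=O)/C=C(\C)CC[C@H]1O[C@]1(C)CCC=C(C)C | intermediate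
10 | (2E,6R,7R)-6,7-epoxyfarnesol | OC/C=C(\C)CC[C@H]1O[C@]1(C)CCC=C(C)C | intermediate
11 | (2E,6R,7R)-6,7-epoxyfarnesal | O=C/C=C(\C)CC[C@H]1O[C@]1(C)CCC=C(C)C | intermediate
12 | C11 tertiary alkylchromium(III) dichloride derived from 11 (ligand omitted, formed in the flask) | O=C/C=C(\C)CC[C@H]1O[C@]1(C)CCCC(C)(C)[Cr](Cl)Cl | intermediate
13 | (1S,2E,6R,7R)-6,7-epoxy-3,7,11,11-tetramethylcycloundec-2-en-1-ol | O[C@H]1/C=C(\C)CC[C@H]2O[C@]2(C)CCCC1(C)C | intermediate
14 | 4-methoxybenzoyl chloride | COc1ccc(cc1)C(Cl)=O | starting material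
15 | (1S,2E,6R,7R)-6,7-epoxy-3,7,11,11-tetramethylcycloundec-2-en-1-yl 4-methoxybenzoate | COc1ccc(C(=O)O[C@H]2/C=C(\C)CC[C@H]3O[C@]3(C)CCCC2(C)C)cc1 | target

Total step count: 9. Longest linear sequence: 9 steps (geraniol to 15).

Steps most likely to fail

1. Step 8 (proposed new method). The tertiary radical may be reduced or simply returned to an isomerised alkene before chromium captures it, the alkylchromium may add to a second molecule instead of across the ring, or the ligand may fail to override a substrate bias so that both aldehyde faces are attacked. The fallback uses known chemistry, sets out from 11 and comes back at 13. Hydroxyselenation of the C10=C11 alkene (PhSeCl, MeCN–H2O, NaHCO3) should give the β-hydroxy selenide F1 as a C10 epimer mixture. Oxidation (H2O2, pyridine) and selenoxide syn-elimination towards C9 give the tertiary allylic alcohol F2. CBr4/PPh3 converts it with allylic transposition into the secondary allylic bromide F3 (C9 epimers, inconsequential). An intramolecular asymmetric Nozaki–Hiyama–Kishi allylation (CrCl2, chiral sulfonamide–oxazoline ligand, Et3N, THF, high dilution) then forms the same C1–C11 bond, because the allylchromium reacts through its γ-carbon C11, and gives (1S,2E,6R,7R,9E)-6,7-epoxy-3,7,11,11-tetramethylcycloundeca-2,9-dien-1-ol F4. Diimide (2-nitrobenzenesulfonylhydrazide, Et3N, CH2Cl2) reduces the 1,2-disubstituted C9=C10 alkene in preference to the trisubstituted C2=C3 alkene and delivers 13.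

2. Step 3. After the alkylation the β-keto ester enolate may open the oxirane intramolecularly (5-exo O- or C-alkylation), or the dianion may attack the oxirane instead of displacing iodide. The fallback sets out from 3 and comes back at 9, bypassing 6 and 8. The lithium azaenolate of acetone N,N-dimethylhydrazone (LDA, THF, −78 → 0 °C) is alkylated by 3 to the neutral hydrazone F5, which carries no enolate that could attack the oxirane. Buffered copper(II)-assisted hydrolysis (Cu(OAc)2, THF–H2O) gives the methyl ketone 4-[(2R,3R)-3-methyl-3-(4-methylpent-3-en-1-yl)oxiran-2-yl]butan-2-one F6. Horner–Wadsworth–Emmons olefination (trimethyl phosphonoacetate, NaH, THF) then gives 9 as the major isomer, and the minor methyl (2Z)-6,7-epoxyfarnesoate F7 is removed by chromatography.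

3. Step 5. The cuprate may open the oxirane, or reversible conjugate addition may erode the alkene geometry. The fallback sets out from 6 and comes back at 9. The sodium enolate of 6 (NaH, THF) is trapped with PhNTf2 as the (Z)-enol triflate F8, and a Negishi coupling (MeZnCl, Pd(PPh3)4, THF, rt) replaces the triflate by methyl with retention of geometry under conditions that do not attack an oxirane.

Further compounds
F1 | step 8 | (2E)-5-[(2R,3R)-3-[4-hydroxy-4-methyl-3-(phenylselanyl)pentyl]-3-methyloxiran-2-yl]-3-methylpent-2-enal (C10 epimers) | O=C/C=C(\C)CC[C@H]1O[C@]1(C)CCC([Se]c1ccccc1)C(C)(C)O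
F2 | step 8 | (2E)-5-[(2R,3R)-3-[(2E)-4-hydroxy-4-methylpent-2-en-1-yl]-3-methyloxiran-2-yl]-3-methylpent-2-enal | O=C/C=C(\C)CC[C@H]1O[C@]1(C)C/C=C/C(C)(C)O
F3 | step 8 | (2E)-5-[(2R,3R)-3-(2-bromo-4-methylpent-3-en-1-yl)-3-methyloxiran-2-yl]-3-methylpent-2-enal (C9 epimers) | O=C/C=C(\C)CC[C@H]1O[C@]1(C)CC(Br)C=C(C)C
F4 | step 8 | (1S,2E,6R,7R,9E)-6,7-epoxy-3,7,11,11-tetramethylcycloundeca-2,9-dien-1-ol | O[C@H]1/C=C(\C)CC[C@H]2O[C@]2(C)C/C=C/C1(C)C
F5 | step 3 | 4-[(2R,3R)-3-methyl-3-(4-methylpent-3-en-1-yl)oxiran-2-yl]butan-2-one N,N-dimethylhydrazone | CC(=NN(C)C)CC[C@H]1O[C@]1(C)CCC=C(C)C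
F6 | step 3 | 4-[(2R,3R)-3-methyl-3-(4-methylpent-3-en-1-yl)oxiran-2-yl]butan-2-one | CC(=O)CC[C@H]1O[C@]1(C)CCC=C(C)C
F7 | step 3 | methyl (2Z,6R,7R)-6,7-epoxyfarnesoate | COC(=O)/C=C(/C)CC[C@H]1O[C@]1(C)CCC=C(C)C
F8 | step 5 | methyl (2Z)-5-[(2R,3R)-3-methyl-3-(4-methylpent-3-en-1-yl)oxiran-2-yl]-3-[(trifluoromethanesulfonyl)oxy]pent-2-enoate | COC(=O)/C=C(\OS(=O)(=O)C(F)(F)F)CC[C@H]1O[C@]1(C)CCC=C(C)C
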